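Cuts: the C6–O vanillate ester; the C4–isopropyl bond (back to a C4 ketone); C1–CH3 and C5–C6 together; then C1–C10 (alkenyl–allyl coupling) and C8–CH3 (carbocupration).
Enabling feature: the hydroazulene has a five-membered ring C1–C5 and a seven-membered ring C1, C5–C10. Quaternary C1 is β and ring-fusion C5 is α to C4, and O6 is β to C4. With C4 as a ketone, conjugate methylation at C1 therefore creates the very enolate whose C5 aldol with a C6 aldehyde closes the seven-membered ring.
Forward order: the C6–C10 chain is built with a Z C8=C9 bond and joined at C10 to a ready-made cyclopentenone. The cycloheptene closes in the key step, then the isopropyl group and the vanillate are added.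
Stereochemistry: C8=C9 (Z) from syn-carbocupration; C1 from a chiral NHC–copper catalyst; C5 and C6 from the zinc aldolate; C4 from attack anti to the C1 methyl group and the C5–C6 bond.

Key step: step 9

Remark: daucane numbering (C1 quaternary fusion carbon, C4 carbinol carbon, C5 fusion CH, C6 ester carbinol, C8=C9 alkene) is used for all intermediates; β is the face of the C1 methyl group, α that of H5.

Step 1
Reactants: 1 tert-butyl(but-3-yn-1-yloxy)dimethylsilane
Product: 3 methyl 5-(tert-butyldimethylsilyloxy)pent-2-ynoate, via lithium acetylide 2 (not isolated)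
Conditions: n-BuLi, THF, −78 °C; ClCO2Me, −78 → 0 °C
Reagents that add atoms: methyl chloroformate, COC(=O)Cl
Why: Deprotonation of the terminal alkyne and C-acylation of lithium acetylide 2 with a chloroformate is the standard alkynoate synthesis, and the silyl ether is inert to it.

Step 2
Reactants: 3 methyl 5-(tert-butyldimethylsilyloxy)pent-2-ynoate
Product: 4 methyl (Z)-5-(tert-butyldimethylsilyloxy)-3-methylpent-2-enoate
Conditions: Me2CuLi (MeLi, CuI), THF, −78 °C; sat. aq NH4Cl at −78 °C
Reagents that add atoms: lithium dimethylcuprate, [Li+].C[Cu-]C (from methyllithium, [Li]C, and CuI)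
Why: Conjugate syn-carbocupration of an alkynoate, with protonation of the alkenylcopper at −78 °C before it can equilibrate through the allenolate, puts CH3 cis to H and therefore C7 cis to the ester carbon (future C10), which fixes the Z C8=C9 bond.

Step 3
Reactants: 4 methyl (Z)-5-(tert-butyldimethylsilyloxy)-3-methylpent-2-enoate
Product: 5 (Z)-5-(tert-butyldimethylsilyloxy)-3-methylpent-2-en-1-ol
Conditions: DIBAL-H (2.2 equiv), CH2Cl2, −78 → 0 °C; aqueous work-up
Reagents that add atoms: none
Why: DIBAL-H reduces the enoate by two 1,2-hydride additions to the allylic alcohol without touching the alkene geometry or the silyl ether.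

Step 4
Reactants: 5 (Z)-5-(tert-butyldimethylsilyloxy)-3-methylpent-2-en-1-ol
Product: 6 (Z)-1-bromo-5-(tert-butyldimethylsilyloxy)-3-methylpent-2-ene
Conditions: CBr4, PPh3, CH2Cl2, −30 → 0 °C
Reagents that add atoms: carbon tetrabromide, BrC(Br)(Br)Br
Why: The Appel reaction replaces the primary allylic hydroxyl by SN2 attack of bromide on the alkoxyphosphonium ion, which at low temperature keeps both the position and the Z geometry of the double bond.

Step 5
Reactants: 7 3-ethoxycyclopent-2-en-1-one
Product: 9 3-(tributylstannyl)cyclopent-2-en-1-one, via lithium stannylcarbinolate 8 (not isolated)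
Conditions: Bu3SnH, LDA, THF, 0 °C; 7, −78 °C; then 1 M aq HCl, 0 °C
Reagents that add atoms: tributyltin hydride, CCCC[SnH](CCCC)CCCC (as tributylstannyllithium); water, O
Why: This is a Stork–Danheiser sequence with a stannyl anion as the nucleophile, in which 1,2-addition to the vinylogous ester gives 8 and acid-induced ionisation, hydration and loss of ethanol transpose it to the β-stannyl enone.

Step 6
Reactants: 6 (Z)-1-bromo-5-(tert-butyldimethylsilyloxy)-3-methylpent-2-ene; 9 3-(tributylstannyl)cyclopent-2-en-1-one
Product: 10 3-[(Z)-5-(tert-butyldimethylsilyloxy)-3-methylpent-2-enyl]cyclopent-2-en-1-one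
Conditions: Pd2(dba)3 (cat.), AsPh3 (cat.), THF, 23 → 45 °C
Reagents that add atoms: none
Why: Stille alkenyl–allyl cross-coupling forms C1–C10 at the unsubstituted terminus of the π-allylpalladium intermediate, keeps the Z geometry because syn/anti exchange at C8 would need a tertiary σ-allyl complex, and runs without base so that the doubly allylic C10 methylene is not deprotonated.

Step 7
Reactants: 10 3-[(Z)-5-(tert-butyldimethylsilyloxy)-3-methylpent-2-enyl]cyclopent-2-en-1-one
Product: 11 3-[(Z)-5-hydroxy-3-methylpent-2-enyl]cyclopent-2-en-1-one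
Conditions: HF·pyridine, pyridine, THF, 0 °C → rt
Reagents that add atoms: none
Why: Buffered fluoride-mediated cleavage of the primary silyl ether avoids the basic conditions that would move C8=C9 into conjugation with the enone.

Step 8
Reactants: 11 3-[(Z)-5-hydroxy-3-methylpent-2-enyl]cyclopent-2-en-1-one
Product: 12 3-[(Z)-3-methyl-5-oxopent-2-enyl]cyclopent-2-en-1-one
Conditions: Dess–Martin periodinane, NaHCO3, CH2Cl2, 0 °C; used at once
Reagents that add atoms: none
Why: Buffered Dess–Martin oxidation is the established way to turn a homoallylic alcohol into a β,γ-unsaturated aldehyde without migration of the double bond, and 12 is carried on without storage.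

Step 9
Reactants: 12 3-[(Z)-3-methyl-5-oxopent-2-enyl]cyclopent-2-en-1-one; 13 dimethylzinc
Product: 17 (3aR,8S,8aS)-8-hydroxy-3a,6-dimethyl-3,3a,4,7,8,8a-hexahydroazulen-1(2H)-one (daucane 1R,5S,6S; trans-fused, 6α-OH), via methylzinc enolate 14 (not isolated), via cis-fused zinc aldolate 15 (not isolated), via trans-fused zinc aldolate 16 (not isolated)
Conditions: (CuOTf)2·C6H6 (2.5 mol %), Ag(I) complex of a chiral sulfonate-bridged bidentate NHC (2.5 mol %, antipode that methylates the Si face of C1), 13 (3 equiv), Et2O, slow addition of 12 at −30 °C, then 22 °C; sat. aq NH4Cl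
Reagents that add atoms: dimethylzinc (13), C[Zn]C
Why: Proposed new method: a chiral NHC–Cu(I)–CH3 species generated from 13 π-binds the enone of 12, adds oxidatively at C1 and reductively eliminates to form C1–CH3, and transmetalation releases methylzinc enolate 14 with its double bond fixed between C4 and C5, so that only C5 can attack the tethered C6 aldehyde. The closest known reaction types are the NHC–copper-catalysed enantioselective addition of dialkylzinc reagents to β-substituted cyclic enones (quaternary carbon) and the copper-catalysed conjugate addition–intramolecular aldol cyclisation of zinc enolates; methyl transfer from 13 to a β-alkylcyclopentenone and closure of a seven-membered ring are the untested extensions. The cycloheptene closes in the 7-(enolexo)-exo-trig mode, helped by the Z C8=C9 bond, which already holds C7 and C10 cis. C1 is set by the ligand (CH3 to the Si face, 1R); C6 is set relative to C5 by the zinc-bridged chair transition state of the ring-locked E enolate (anti aldol, H5 and H6 trans-diaxial, O6 equatorial); C5 is bonded first on the face that carries C10 (cis-fused 15) and, because zinc aldolates revert readily, warming is meant to pass 15 back through 14 into chelate 16, in which the three ring bonds of C5 are equatorial and H5 lies anti to the C1 methyl group. The step needs 1,4-methylation beside a free aldehyde, which the inertness of 13 towards aldehydes without a Lewis-basic promoter and the base-free medium (no migration of the two skipped C=C bonds) secure, and it needs slow addition of 12 to keep the aldol intramolecular. It also needs the trans ring fusion, which rests on the aldolate equilibrium alone and is therefore the first risk treated below.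

Step 10
Reactants: 17 (3aR,8S,8aS)-8-hydroxy-3a,6-dimethyl-3,3a,4,7,8,8a-hexahydroazulen-1(2H)-one
Product: 18 (3aR,8S,8aS)-3a,6-dimethyl-8-(triethylsilyloxy)-3,3a,4,7,8,8a-hexahydroazulen-1(2H)-one
Conditions: TESCl, imidazole, CH2Cl2, 0 °C
Reagents that add atoms: chlorotriethylsilane, CC[Si](Cl)(CC)CC
Why: Silylation of the secondary alcohol under mild imidazole catalysis blocks retro-aldol cleavage and alkoxide formation in the next step and leaves C5 untouched.

Step 11
Reactants: 18 (3aR,8S,8aS)-3a,6-dimethyl-8-(triethylsilyloxy)-3,3a,4,7,8,8a-hexahydroazulen-1(2H)-one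
Product: 19 6-O-triethylsilyl-jaeschkeanadiol (daucane 1R,4R,5S,6S; 4β-OH, 4α-isopropyl, 6α-OTES)
Conditions: i-PrMgCl, anhydrous CeCl3, THF, −78 °C; sat. aq NH4Cl
Reagents that add atoms: isopropylmagnesium chloride, CC(C)[Mg]Cl
Why: Organocerium 1,2-addition, whose low basicity suppresses enolisation at C3/C5, β-elimination of the silyloxy group and β-hydride reduction, should take place on the α face of the C4 carbonyl, next to H5 and opposite both the C1 methyl group and the C5–C6 bond, to set C4 as R (OH β, isopropyl α).

Step 12
Reactants: 19 6-O-triethylsilyl-jaeschkeanadiol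
Product: 20 jaeschkeanadiol, (3R,3aS,4S,8aR)-6,8a-dimethyl-3-(propan-2-yl)-1,2,3,3a,4,5,8,8a-octahydroazulene-3,4-diol
Conditions: HF·pyridine, pyridine, THF, 0 °C
Reagents that add atoms: none
Why: Buffered HF·pyridine removes the triethylsilyl ether without ionising the tertiary C4 alcohol.

Step 13
Reactants: 21 vanillic acid
Product: 23 4-(tert-butyldimethylsilyloxy)-3-methoxybenzoic acid, via bis-silylated vanillate 22 (not isolated)
Conditions: TBSCl (2.5 equiv), imidazole, DMF, rt; then AcOH–THF–H2O, rt
Reagents that add atoms: tert-butyldimethylsilyl chloride, CC(C)(C)[Si](C)(C)Cl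
Why: Exhaustive silylation followed by selective hydrolysis of the far more labile silyl ester 22 leaves the phenol masked and the acid free.

Step 14
Reactants: 20 jaeschkeanadiol; 23 4-(tert-butyldimethylsilyloxy)-3-methoxybenzoic acid
Product: 24 O-tert-butyldimethylsilyl-teferin (6-O-[4-(tert-butyldimethylsilyloxy)-3-methoxybenzoyl]jaeschkeanadiol)
Conditions: DCC, DMAP (cat.), CH2Cl2, rt
Reagents that add atoms: none
Why: Steglich esterification acylates the secondary C6 hydroxyl with retention at C6, while the tertiary C4 hydroxyl is too hindered to react.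

Step 15
Reactants: 24 O-tert-butyldimethylsilyl-teferin
Product: 25 teferin
Conditions: TBAF, AcOH, THF, 0 °C
Reagents that add atoms: none
Why: Buffered fluoride cleaves the aryl silyl ether within minutes and leaves the hindered benzoate, the tertiary alcohol and the alkene untouched.

Compound list
1 | tert-butyl(but-3-yn-1-yloxy)dimethylsilane | C#CCCO[Si](C)(C)C(C)(C)C | starting material
2 | [4-(tert-butyldimethylsilyloxy)but-1-yn-1-yl]lithium | [Li]C#CCCO[Si](C)(C)C(C)(C)C | intermediate
3 | methyl 5-(tert-butyldimethylsilyloxy)pent-2-ynoate | COC(=O)C#CCCO[Si](C)(C)C(C)(C)C | intermediate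
4 | methyl (Z)-5-(tert-butyldimethylsilyloxy)-3-methylpent-2-enoate | COC(=O)/C=C(C)\CCO[Si](C)(C)C(C)(C)C | intermediate
5 | (Z)-5-(tert-butyldimethylsilyloxy)-3-methylpent-2-en-1-ol | OC/C=C(C)\CCO[Si](C)(C)C(C)(C)C | intermediate
6 | (Z)-1-bromo-5-(tert-butyldimethylsilyloxy)-3-methylpent-2-ene | BrC/C=C(C)\CCO[Si](C)(C)C(C)(C)C | intermediate
7 | 3-ethoxycyclopent-2-en-1-one | CCOC1=CC(=O)CC1 | starting material
8 | lithium 3-ethoxy-1-(tributylstannyl)cyclopent-2-en-1-olate (racemic) | CCOC1=CC(O[Li])([Sn](CCCC)(CCCC)CCCC)CC1 | intermediate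
9 | 3-(tributylstannyl)cyclopent-2-en-1-one | CCCC[Sn](CCCC)(CCCC)C1=CC(=O)CC1 | intermediate
10 | 3-[(Z)-5-(tert-butyldimethylsilyloxy)-3-methylpent-2-enyl]cyclopent-2-en-1-one | O=C1C=C(C/C=C(C)\CCO[Si](C)(C)C(C)(C)C)CC1 | intermediate
11 | 3-[(Z)-5-hydroxy-3-methylpent-2-enyl]cyclopent-2-en-1-one | O=C1C=C(C/C=C(C)\CCO)CC1 | intermediate
12 | 3-[(Z)-3-methyl-5-oxopent-2-enyl]cyclopent-2-en-1-one | O=CC/C(C)=C\CC1=CC(=O)CC1 | intermediate
13 | dimethylzinc | C[Zn]C | starting material
14 | methylzinc enolate, (1R)-configured, C4=C5 enolate carrying the free C6 aldehyde | O=CC/C(C)=C\C[C@@]1(C)CCC(O[Zn]C)=C1 | intermediate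
15 | cis-fused methylzinc aldolate (daucane 1R,5R,6R) | C[Zn]O[C@@H]1CC(C)=CC[C@@]2(C)CCC(=O)[C@@H]12 | intermediate
16 | trans-fused methylzinc aldolate (daucane 1R,5S,6S) | C[Zn]O[C@H]1CC(C)=CC[C@@]2(C)CCC(=O)[C@H]12 | intermediate
17 | (3aR,8S,8aS)-8-hydroxy-3a,6-dimethyl-3,3a,4,7,8,8a-hexahydroazulen-1(2H)-one | O[C@H]1CC(C)=CC[C@@]2(C)CCC(=O)[C@H]12 | intermediate
18 | (3aR,8S,8aS)-3a,6-dimethyl-8-(triethylsilyloxy)-3,3a,4,7,8,8a-hexahydroazulen-1(2H)-one | CC[Si](CC)(CC)O[C@H]1CC(C)=CC[C@@]2(C)CCC(=O)[C@H]12 | intermediate
19 | 6-O-triethylsilyl-jaeschkeanadiol (daucane 1R,4R,5S,6S) | CC[Si](CC)(CC)O[C@H]1CC(C)=CC[C@@]2(C)CC[C@@](O)(C(C)C)[C@H]12 | intermediate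
20 | jaeschkeanadiol | O[C@H]1CC(C)=CC[C@@]2(C)CC[C@@](O)(C(C)C)[C@H]12 | intermediate
21 | vanillic acid | COc1cc(C(=O)O)ccc1O | starting material
22 | tert-butyldimethylsilyl 4-(tert-butyldimethylsilyloxy)-3-methoxybenzoate | COc1cc(C(=O)O[Si](C)(C)C(C)(C)C)ccc1O[Si](C)(C)C(C)(C)C | intermediate
23 | 4-(tert-butyldimethylsilyloxy)-3-methoxybenzoic acid | COc1cc(C(=O)O)ccc1O[Si](C)(C)C(C)(C)C | intermediate
24 | O-tert-butyldimethylsilyl-teferin | COc1cc(C(=O)O[C@H]2CC(C)=CC[C@@]3(C)CC[C@@](O)(C(C)C)[C@H]23)ccc1O[Si](C)(C)C(C)(C)C | intermediate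
25 | teferin | COc1cc(C(=O)O[C@H]2CC(C)=CC[C@@]3(C)CC[C@@](O)(C(C)C)[C@H]23)ccc1O | target

Total steps: 15. Longest linear sequence: 13 (steps 1–4, 6–12, 14, 15).

Steps most likely to fail

Risk 1 (step 9):
- What may go wrong: methyl transfer from 13 to the β-alkylcyclopentenone may be too slow, and the zinc enolate may be quenched by proton transfer from the acidic C7 methylene. Above all, the aldolate equilibrium may stay on the cis-fused side, because closure on the face of the tether is the faster mode and the cis-fused hydroazulenone is not clearly higher in energy.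
- Fallback: it uses known chemistry, sets out from 7 and returns at 17. It forms C5–C6 intermolecularly and closes the ring at C8=C9 instead.
- Enone: allylmagnesium bromide adds to 7 to give 1-allyl-3-ethoxycyclopent-2-en-1-ol F1. Dilute acid transposes this to 3-allylcyclopent-2-en-1-one F2 (Stork–Danheiser).
- Quaternary carbon: NHC–copper-catalysed enantioselective addition of trimethylaluminium, a reaction established for β-alkylcyclopentenones, sets C1 and gives the dimethylaluminium enolate F3. TESOTf traps it as the triethylsilyl enol ether F4.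
- Aldol: methyllithium releases the lithium enolate F5, which adds at −78 °C to 3-methylbut-3-enal F6 (Dess–Martin oxidation of 3-methylbut-3-en-1-ol). Addition occurs on the face away from the larger allyl group, so that C6 ends trans to C10, and through a closed chair (anti). The product is the aldol (1R,5S,6S)-5-(1-hydroxy-3-methylbut-3-enyl)-1-allyl-1-methylcyclopentan-4-one F7.
- Ring closure: ring-closing metathesis with a second-generation Grubbs catalyst joins the allyl and methallyl ends to C8=C9 and delivers 17.

Risk 2 (step 11):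
- What may go wrong: enolisation, β-elimination of the silyloxy group or shielding of the α face by the C6 silyl ether may outrun addition of the branched nucleophile.
- Fallback: it sets out from 18 and returns at 19.
- Addition: the flat 2-propenylcerium reagent, which has no β-hydrogen (2-propenylmagnesium bromide, CeCl3, THF, −78 °C), adds to the same α face. This gives the isopropenyl carbinol 6-O-triethylsilyl-11,12-didehydrojaeschkeanadiol F8.
- Hydrogenation: Wilkinson's catalyst saturates only the 1,1-disubstituted alkene, leaves the trisubstituted C8=C9 bond and gives 19.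

Risk 3 (step 6):
- What may go wrong: slow transmetalation of the electron-poor stannane may give the π-allylpalladium intermediate time to lose its Z geometry, to couple at C8 or to homocouple.
- Fallback: it reverses the polarity, sets out from 5 (with 7) and returns at 10.
- Nucleophile: hexachloroacetone and PPh3 convert 5 without allylic shift into (Z)-1-chloro-5-(tert-butyldimethylsilyloxy)-3-methylpent-2-ene F9. Activated barium (BaI2, lithium biphenylide, THF, −78 °C) turns this into the (Z)-allylbarium chloride F10.
- Addition: allylbarium reagents add to carbonyl groups through their α-carbon with retention of geometry. F10 thus attacks the carbonyl of 7 with C10 to give 3-ethoxy-1-[(Z)-5-(tert-butyldimethylsilyloxy)-3-methylpent-2-enyl]cyclopent-2-en-1-ol F11.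
- Transposition: a short treatment with cold dilute HCl transposes F11 to 10.

Further compounds
F1 | step 9 | 1-allyl-3-ethoxycyclopent-2-en-1-ol (racemic) | C=CCC1(O)C=C(OCC)CC1
F2 | step 9 | 3-allylcyclopent-2-en-1-one | C=CCC1=CC(=O)CC1
F3 | step 9 | dimethylaluminium enolate of 3-allyl-3-methylcyclopentanone (daucane 1R) | C=CC[C@@]1(C)CCC(O[Al](C)C)=C1
F4 | step 9 | triethylsilyl enol ether of 3-allyl-3-methylcyclopentanone (daucane 1R) | C=CC[C@@]1(C)CCC(O[Si](CC)(CC)CC)=C1
F5 | step 9 | lithium enolate of 3-allyl-3-methylcyclopentanone (daucane 1R) | C=CC[C@@]1(C)CCC(O[Li])=C1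
F6 | step 9 | 3-methylbut-3-enal | C=C(C)CC=O
F7 | step 9 | aldol, daucane (1R,5S,6S), with allyl on C1 and 1-hydroxy-3-methylbut-3-enyl on C5 | C=CC[C@@]1(C)CCC(=O)[C@@H]1[C@@H](O)CC(C)=C
F8 | step 11 | 6-O-triethylsilyl-11,12-didehydrojaeschkeanadiol (isopropenyl carbinol) | CC[Si](CC)(CC)O[C@H]1CC(C)=CC[C@@]2(C)CC[C@@](O)(C(C)=C)[C@H]12
F9 | step 6 | (Z)-1-chloro-5-(tert-butyldimethylsilyloxy)-3-methylpent-2-ene | ClC/C=C(C)\CCO[Si](C)(C)C(C)(C)C
F10 | step 6 | [(Z)-5-(tert-butyldimethylsilyloxy)-3-methylpent-2-enyl]barium chloride | Cl[Ba]C/C=C(C)\CCO[Si](C)(C)C(C)(C)C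
F11 | step 6 | 3-ethoxy-1-[(Z)-5-(tert-butyldimethylsilyloxy)-3-methylpent-2-enyl]cyclopent-2-en-1-ol (racemic) | CCOC1=CC(O)(C/C=C(C)\CCO[Si](C)(C)C(C)(C)C)CC1
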